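**Retrosynthetic overview**

1. Target ⇒ acetonide hydrolysis and 7‑O Mitsunobu etherification: 5,7‑dihydroxycoumarin + a C15 dienol acetonide.
2. Key disconnection C7–C8 (sp2–sp3; side chain numbered C1–C11 from the ether CH2): visible‑light nickel/iridium deoxygenative alkenylation of a primary alcohol with (2E,6E)‑7‑iodo‑3‑methylocta‑2,6‑dien‑1‑ol.
3. Alcohol partner: double MeMgBr addition to 2,3‑O‑isopropylidene‑D‑erythronolactone, which supplies both stereocentres (C9, C10) and the C11 carbinol.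
4. Iododienol: geranyl acetate (2E bought) by selective ozonolysis, Corey–Fuchs/methylation and hydrozirconation–iodination (sets 6E).
5. Rings: none is built; the coumarin bicycle is bought intact and the dioxolane of the starting lactone is carried to the last step and then hydrolysed.

Assumption: the given SMILES defines the target (2E,6E,9R,10R in the side‑chain numbering above); geranyl acetate, 2,3‑O‑isopropylidene‑D‑erythronolactone, 5,7‑dihydroxycoumarin and the benzoxazolium activator are bought.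

**Route**

Step 1
Reactants: 1 geranyl acetate
Product: 3 (2E)-3-methyl-6-oxohex-2-en-1-yl acetate, via secondary ozonide 2 (not isolated)
Conditions: O3 (1.0 equiv, metered), CH2Cl2, −78 °C; then Me2S, −78 °C → rt
Reagents that add atoms: ozone, [O-][O+]=O
Why: Chemoselective ozonolysis, because ozone attacks the electron‑rich 6,7‑alkene much faster than the 2,3‑alkene deactivated by the allylic acetate, and reductive work‑up of the ozonide gives the aldehyde with the 2E geometry untouched.

Step 2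
Reactants: 3 (2E)-3-methyl-6-oxohex-2-en-1-yl acetate
Product: 4 (2E)-7,7-dibromo-3-methylhepta-2,6-dien-1-yl acetate
Conditions: CBr4 (2 equiv), PPh3 (4 equiv), CH2Cl2, 0 °C
Reagents that add atoms: carbon tetrabromide, BrC(Br)(Br)Br
Why: First stage of the Corey–Fuchs sequence (Ramirez dibromo‑olefination), a Wittig reaction of in‑situ Ph3P=CBr2 with an unhindered aldehyde that leaves the allylic acetate and the alkene alone.

Step 3
Reactants: 4 (2E)-7,7-dibromo-3-methylhepta-2,6-dien-1-yl acetate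
Product: 6 (2E)-3-methyloct-2-en-6-yn-1-ol, via dilithium alkoxide acetylide 5 (not isolated)
Conditions: n-BuLi (4.3 equiv), THF, −78 → 0 °C; then MeI (1.3 equiv), −78 °C → rt; then H2O
Reagents that add atoms: iodomethane, CI
Why: Second stage of the Corey–Fuchs sequence (Br/Li exchange, Fritsch–Buttenberg–Wiechell rearrangement, deprotonation) gives the lithium acetylide, which is C‑methylated by MeI, while the extra n‑BuLi deliberately cleaves the acetate so the C1 alcohol is freed in the same operation.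

Step 4
Reactants: 6 (2E)-3-methyloct-2-en-6-yn-1-ol
Product: 8 (2E,6E)-7-iodo-3-methylocta-2,6-dien-1-ol, via C7-alkenylzirconocene 7 (not isolated)
Conditions: Cp2Zr(H)Cl (3.0 equiv), THF, rt → 50 °C; then I2, 0 °C; aq. Na2S2O3 work‑up
Reagents that add atoms: iodine, II
Why: Hydrozirconation–iodination, in which Zr–H adds syn across the alkyne, excess reagent at 50 °C equilibrates zirconium onto the less hindered methyl‑bearing carbon, and iodinolysis with retention places iodine trans to the C5 chain (6E), the trisubstituted C2=C3 alkene being inert to Cp2Zr(H)Cl.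

Step 5
Reactants: 9 2,3-O-isopropylidene-D-erythronolactone
Product: 11 2-[(4R,5R)-5-(hydroxymethyl)-2,2-dimethyl-1,3-dioxolan-4-yl]propan-2-ol, via keto alkoxide 10 (not isolated)
Conditions: MeMgBr (3.0 equiv), THF, 0 °C → rt; then H2O
Reagents that add atoms: methylmagnesium bromide, C[Mg]Br
Why: Double Grignard addition to the lactone builds the C11 dimethylcarbinol, addition to the transient ketone outruns enolisation, and both stereocentres (lactone α‑carbon = C10, β‑carbon = C9, both R) are those bought in D‑erythronolactone.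

Step 6
Reactants: 8 (2E,6E)-7-iodo-3-methylocta-2,6-dien-1-ol; 11 2-[(4R,5R)-5-(hydroxymethyl)-2,2-dimethyl-1,3-dioxolan-4-yl]propan-2-ol
Product: 13 (2E,6E)-8-[(4R,5R)-5-(2-hydroxypropan-2-yl)-2,2-dimethyl-1,3-dioxolan-4-yl]-3,7-dimethylocta-2,6-dien-1-ol, via benzoxazoline adduct 12 (not isolated)
Conditions: 11 (1.6 equiv), 5,7-di-tert-butyl-3-phenylbenzoxazolium tetrafluoroborate (1.5 equiv), pyridine (1.5 equiv), MTBE, rt, 15 min; then 8 (1.0 equiv), [Ir(ppy)2(dtbbpy)]PF6 (1.5 mol %), NiBr2(dtbbpy) (5 mol %), quinuclidine (1.75 equiv), degassed DMA, 450 nm LEDs, rt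
Reagents that add atoms: none
Why: Proposed new method: the primary hydroxyl of 11 condenses with the benzoxazolium salt far faster than the tertiary one to give aminal 12, photoexcited trivalent iridium oxidises its N‑aryl nitrogen, quinuclidine removes the aminal C–H and β‑scission (driven by formation of the benzoxazolone) releases the primary C8 radical, which has no fragmentable β‑bond and never becomes a carbanion or a carbon bearing a leaving group (so neither β‑alkoxide elimination nor oxolane closure by the free tertiary alcohol can occur), while zerovalent nickel inserts into the alkenyl C–I bond of 8 with retention, the divalent alkenylnickel captures the radical and the resulting trivalent nickel reductively eliminates the C7–C8 bond faster than the 1‑methylalkenyl ligand can isomerise, so 6E is kept and the bought C9/C10 centres are untouched; the closest known reaction type is the NHC‑mediated deoxygenative nickel metallaphotoredox arylation of alcohols with aryl halides, which to my knowledge has not been shown for a trisubstituted alkenyl iodide or an unprotected 1,4‑diol.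

Step 7
Reactants: 13 (2E,6E)-8-[(4R,5R)-5-(2-hydroxypropan-2-yl)-2,2-dimethyl-1,3-dioxolan-4-yl]-3,7-dimethylocta-2,6-dien-1-ol; 14 5,7-dihydroxycoumarin
Product: 15 5-hydroxy-7-{[(2E,6E)-8-[(4R,5R)-5-(2-hydroxypropan-2-yl)-2,2-dimethyl-1,3-dioxolan-4-yl]-3,7-dimethylocta-2,6-dien-1-yl]oxy}-2H-chromen-2-one
Conditions: 14 (2.0 equiv), PPh3 (1.3 equiv), DIAD (1.3 equiv), THF, 0 °C → rt
Reagents that add atoms: none
Why: Mitsunobu etherification, an SN2 displacement at the activated primary allylic carbon by the more acidic and less hindered 7‑OH of excess 14, with the tertiary alcohol inert and no stereocentre involved.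

Step 8
Reactants: 15 5-hydroxy-7-{[(2E,6E)-8-[(4R,5R)-5-(2-hydroxypropan-2-yl)-2,2-dimethyl-1,3-dioxolan-4-yl]-3,7-dimethylocta-2,6-dien-1-yl]oxy}-2H-chromen-2-one
Product: 16 5-hydroxy-7-{[(2E,6E,9R,10R)-9,10,11-trihydroxy-3,7,11-trimethyldodeca-2,6-dien-1-yl]oxy}-2H-chromen-2-one
Conditions: AcOH/H2O (4:1), 45 °C
Reagents that add atoms: none
Why: Acid‑catalysed acetal hydrolysis under conditions too mild to ionise the allylic aryl ether or dehydrate the tertiary alcohol releases the (9R,10R)‑triol without touching either stereocentre.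

**Compound list**

1 | geranyl acetate, (2E)-3,7-dimethylocta-2,6-dien-1-yl acetate | CC(=O)OC/C=C(\C)CCC=C(C)C | starting material
2 | secondary ozonide, (2E)-5-(5,5-dimethyl-1,2,4-trioxolan-3-yl)-3-methylpent-2-en-1-yl acetate (ring carbon racemic) | CC(=O)OC/C=C(\C)CCC1OOC(C)(C)O1 | intermediate
3 | (2E)-3-methyl-6-oxohex-2-en-1-yl acetate | CC(=O)OC/C=C(\C)CCC=O | intermediate
4 | (2E)-7,7-dibromo-3-methylhepta-2,6-dien-1-yl acetate | CC(=O)OC/C=C(\C)CCC=C(Br)Br | intermediate
5 | dilithium salt (alkoxide and acetylide) of (2E)-3-methylhept-2-en-6-yn-1-ol | [Li+].[Li+].[O-]C/C=C(\C)CCC#[C-] | intermediate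
6 | (2E)-3-methyloct-2-en-6-yn-1-ol | OC/C=C(\C)CCC#CC | intermediate
7 | (2E,6E) C7‑alkenylzirconocene chloride of 6 as its O‑zirconocene alkoxide, Cp2Zr(Cl)–C(CH3)=CH–CH2CH2–C(CH3)=CH–CH2–O–Zr(Cl)Cp2 (Zr on C7, cis to H6) | C/C(=C\CC/C(C)=C/CO[Zr](Cl)(C1C=CC=C1)C1C=CC=C1)[Zr](Cl)(C1C=CC=C1)C1C=CC=C1 | intermediate
8 | (2E,6E)-7-iodo-3-methylocta-2,6-dien-1-ol | OC/C=C(\C)CC/C=C(\C)I | intermediate
9 | 2,3-O-isopropylidene-D-erythronolactone, (3aR,6aR)-2,2-dimethyldihydrofuro[3,4-d][1,3]dioxol-4(3aH)-one | O=C1[C@@H]2OC(C)(C)O[C@@H]2CO1 | starting material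
10 | 1-[(4R,5R)-5-{[(bromomagnesio)oxy]methyl}-2,2-dimethyl-1,3-dioxolan-4-yl]ethan-1-one | CC(=O)[C@@H]1OC(C)(C)O[C@@H]1CO[Mg]Br | intermediate
11 | 2-[(4R,5R)-5-(hydroxymethyl)-2,2-dimethyl-1,3-dioxolan-4-yl]propan-2-ol | CC(C)(O)[C@@H]1OC(C)(C)O[C@@H]1CO | intermediate
12 | 2-[(4R,5R)-5-{[(5,7-di-tert-butyl-3-phenyl-2,3-dihydro-1,3-benzoxazol-2-yl)oxy]methyl}-2,2-dimethyl-1,3-dioxolan-4-yl]propan-2-ol (aminal carbon unassigned) | CC(C)(O)[C@@H]1OC(C)(C)O[C@@H]1COC3Oc4c(C(C)(C)C)cc(C(C)(C)C)cc4N3c5ccccc5 | intermediate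
13 | (2E,6E)-8-[(4R,5R)-5-(2-hydroxypropan-2-yl)-2,2-dimethyl-1,3-dioxolan-4-yl]-3,7-dimethylocta-2,6-dien-1-ol | OC/C=C(\C)CC/C=C(\C)C[C@H]1OC(C)(C)O[C@H]1C(C)(C)O | intermediate
14 | 5,7-dihydroxycoumarin, 5,7-dihydroxy-2H-chromen-2-one | O=c1ccc2c(O)cc(O)cc2o1 | starting material
15 | 5-hydroxy-7-{[(2E,6E)-8-[(4R,5R)-5-(2-hydroxypropan-2-yl)-2,2-dimethyl-1,3-dioxolan-4-yl]-3,7-dimethylocta-2,6-dien-1-yl]oxy}-2H-chromen-2-one | C/C(=C\COc1cc(O)c2ccc(=O)oc2c1)CC/C=C(\C)C[C@H]1OC(C)(C)O[C@H]1C(C)(C)O | intermediate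
16 | 5-hydroxy-7-{[(2E,6E,9R,10R)-9,10,11-trihydroxy-3,7,11-trimethyldodeca-2,6-dien-1-yl]oxy}-2H-chromen-2-one (CNP0174708.3) | C/C(=C\COc1cc(O)c2ccc(=O)oc2c1)CC/C=C(\C)C[C@@H](O)[C@@H](O)C(C)(C)O | target

**Step count and risks**

Total steps: 8. Longest linear sequence: 7 steps (1 → 3 → 4 → 6 → 8 → 13 → 15 → 16); step 5 is the one‑step side branch.

Most likely to fail:

Step 6 (the proposed new coupling). The risks are partial condensation at the tertiary hydroxyl, hydrogen abstraction at the allylic carbinol C–H of 8, and untested behaviour of a 1‑methylalkenyl iodide in this manifold. The fallback uses known chemistry, sets out from 11 and 8 and comes back at 13. Compound 11 is silylated twice (TMSCl, imidazole, DMF) to the bis(trimethylsilyl) ether F1. K2CO3 in MeOH at 0 °C frees only the primary hydroxyl, giving [(4R,5R)-2,2-dimethyl-5-{2-[(trimethylsilyl)oxy]propan-2-yl}-1,3-dioxolan-4-yl]methanol F2; the tertiary oxygen stays capped so that it cannot close an oxolane once C8 carries a leaving group. Appel iodination (I2, PPh3, imidazole, CH2Cl2, 0 °C) gives the iodide F3. A thermal nickel‑catalysed reductive cross‑electrophile coupling of F3 with 8 (NiI2, 4,4'-di-tert-butyl-2,2'-bipyridine, Mn powder, DMPU, rt) gives the coupled silyl ether F4, still through a C8 radical and therefore without β‑alkoxide elimination. Citric acid in MeOH removes the silyl group and returns 13.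

Step 4 (regiochemistry of hydrozirconation, expected near 10:1 for methyl versus primary alkyl). The fallback sets out from 4 and comes back at 8. Compound 4 is treated with n‑BuLi and then TMSCl, with a dilute HCl work‑up, to give (2E)-3-methyl-7-(trimethylsilyl)hept-2-en-6-yn-1-ol F5. Hydroalumination with i‑Bu2AlH in heptane puts aluminium on the silyl‑bearing carbon with net anti addition; MeLi then MeI methylates that carbon with retention to give (2E,6E)-3-methyl-7-(trimethylsilyl)octa-2,6-dien-1-ol F6. Iododesilylation with NIS in hexafluoroisopropanol, with retention, gives 8. Here silicon, not sterics, fixes the regiochemistry.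

Step 7 (7‑O versus 5‑O selectivity and bis‑alkylation in the Mitsunobu reaction). The fallback sets out from 14 and 13 and comes back at 15. Compound 14 is acetylated (Ac2O, pyridine) to 2-oxo-2H-chromene-5,7-diyl diacetate F7. Imidazole in MeOH removes the more activated, unhindered 7‑acetate first, giving 7-hydroxy-2-oxo-2H-chromen-5-yl acetate F8. Mitsunobu coupling of F8 with 13 (PPh3, DIAD, THF) gives the 5‑O‑acetyl ether F9, and K2CO3 in MeOH at 0 °C removes the acetate to return 15.

**Further compounds**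

F1 | step 6 | trimethyl{[(4R,5R)-2,2-dimethyl-5-{2-[(trimethylsilyl)oxy]propan-2-yl}-1,3-dioxolan-4-yl]methoxy}silane | C[Si](C)(C)OC[C@H]1OC(C)(C)O[C@H]1C(C)(C)O[Si](C)(C)C
F2 | step 6 | [(4R,5R)-2,2-dimethyl-5-{2-[(trimethylsilyl)oxy]propan-2-yl}-1,3-dioxolan-4-yl]methanol | OC[C@H]1OC(C)(C)O[C@H]1C(C)(C)O[Si](C)(C)C
F3 | step 6 | (4S,5R)-4-(iodomethyl)-2,2-dimethyl-5-{2-[(trimethylsilyl)oxy]propan-2-yl}-1,3-dioxolane | IC[C@H]1OC(C)(C)O[C@H]1C(C)(C)O[Si](C)(C)C
F4 | step 6 | (2E,6E)-8-[(4R,5R)-2,2-dimethyl-5-{2-[(trimethylsilyl)oxy]propan-2-yl}-1,3-dioxolan-4-yl]-3,7-dimethylocta-2,6-dien-1-ol | OC/C=C(\C)CC/C=C(\C)C[C@H]1OC(C)(C)O[C@H]1C(C)(C)O[Si](C)(C)C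
F5 | step 4 | (2E)-3-methyl-7-(trimethylsilyl)hept-2-en-6-yn-1-ol | OC/C=C(\C)CCC#C[Si](C)(C)C
F6 | step 4 | (2E,6E)-3-methyl-7-(trimethylsilyl)octa-2,6-dien-1-ol | OC/C=C(\C)CC/C=C(\C)[Si](C)(C)C
F7 | step 7 | 2-oxo-2H-chromene-5,7-diyl diacetate | CC(=O)Oc1cc(OC(C)=O)c2ccc(=O)oc2c1
F8 | step 7 | 7-hydroxy-2-oxo-2H-chromen-5-yl acetate | Oc1cc(OC(C)=O)c2ccc(=O)oc2c1
F9 | step 7 | 7-{[(2E,6E)-8-[(4R,5R)-5-(2-hydroxypropan-2-yl)-2,2-dimethyl-1,3-dioxolan-4-yl]-3,7-dimethylocta-2,6-dien-1-yl]oxy}-2-oxo-2H-chromen-5-yl acetate | C/C(=C\COc1cc(OC(C)=O)c2ccc(=O)oc2c1)CC/C=C(\C)C[C@H]1OC(C)(C)O[C@H]1C(C)(C)O
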